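Take the cedar curve and replace it by its mean; I did that first, since cedar was the flask asked about.

all flasks: catalyst 0.34 mM

| run | substrate | temperature | remark | time |
|---|---|---|---|---|
| cedar | 0.038 M | 40 °C | the very flask that is asked about, followed so far |  |
| alder | 0.019 M | 25 °C | run made earlier |  |
| flask | 0.038 M | 40 °C |  | 2.0 h |

| run | time / min | target / % |
|---|---|---|
| cedar | 8.00 | 22.6 |
| cedar | 12.0 | 22.7 |
| cedar | 20.0 | 21.4 |
| cedar | 25.0 | 21.6 |
| cedar | 40.0 | 20.8 |
| cedar | 60.0 | 21.4 |
| cedar | 90.0 | 21.7 |
| alder | 1.00 | 15.9 |
| alder | 1.33 | 18.9 |
| alder | 2.00 | 22.4 |
| alder | 3.00 | 23.0 |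
| alder | 5.00 | 20.5 |
| alder | 8.00 | 16.1 |
| alder | 12.0 | 11.9 |

(each reading ± 0.5 percentage points)

- north-west: at 2.0 h raise the temperature by 15 K, then wait 1.0 h
- south: at 2.0 h add substrate, 50.0% of the amount charged, then wait 1.0 h
- north: at 2.0 h add catalyst, 100% of the amount charged, then wait 1.0 h
- east: change nothing and wait 1.0 h more

- what is added takes up no volume worth counting
- a reading or a percentage of target counts all its forms, free or not

1. target, in percent of the substrate first charged, at 2.0 h
2. which option adds most target ("none" when 2 percentage points or less is all one gets) (north-west / south / north / east / none)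
3. target present, in percent of the substrate first charged, after north-west
4. target present, in percent of the substrate first charged, after south

The cedar readings lay flat from 8.00 min to 90.0 min, so I took their mean, 21.7%, and called it the plateau level. Its error was 0.19 percentage points. But a mean can hide a misfit, so I checked the cedar reading furthest off: 22.7% stood 1.00 point above it, less than 2 standard deviations. So I committed to the plateau level for cedar at 2.0 h. But a flat line doesn't say why it is flat, and the alder run fell from 23.0% at 3.00 min to 11.9% at 12.0 min, so target could react further.

The forecast gave 21.5% (21% to 22%), 21.4% after north-west, 21.5% after south, and as best: none. Its ground was “The simplest reading is that the catalyst dies within minutes at 40 °C, freezing the mixture”.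

The flask gave 21.8%, then 40.0% after north-west and 32.8% after south, so the best option was north-west, with a gain of 18 points.

    target ⇌ isomer of the product (K = 2.10, k = 0.0390 /s, Ea = 81.0 kJ/mol, ΔH = −63.0 kJ/mol)
    crystals ⇌ target, rate k2*(cs2 - [target]) while solid is left; crystals form when [target] > cs2 (solubility = 17.0 mM, k = 0.420 /s)
    substrate → side product (k = 0.00470 /s, Ea = 79.0 kJ/mol)
    substrate + catalyst → catalyst + target (k = 29.0 /M/s, Ea = 47.0 kJ/mol)
    (constants at 40 °C)

The catalyst in the flask still stood at 100% at 120 min, so the plateau was no stop by dead catalyst; substrate stood at 0%, and isomer of the product at 2.10 times target. With the step from target to isomer of the product struck out, the flask gave 67.7%, so that step is the main reason for the level. The plateau level is a third of that amount, and north-west raised target's share to 59.1%.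

In the neighbour flask with 8.5 × 10⁻⁵ M of catalyst, the starting ratio of the catalysed step to the side-product step falls from 2.1 to 0.524, which scales the plateau level to 11.0%. The computed neighbour flask gave 11.1%.

Readings and results were generated by integration with made-up constants; the scatter is artificial.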